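South was charged with 1.60 times the L (initiator) of west, so I set out to find R, the average chain length in south divided by that in west.

| setting | red | grey | west | south |
|---|---|---|---|---|
| Z | 0.10 M | 0.10 M | 0.10 M | 0.10 M |
| L | 1.3 mM | 3.3 mM | 2.5 mM | 4.0 mM |
| remark | run made earlier | run made earlier |  |  |
| time |  |  | 6.0 h | 6.0 h |

| run | time / h | J / % |
|---|---|---|
| red | 0.500 | 1.8 |
| red | 0.833 | 4.3 |
| red | 1.50 | 7.8 |
| red | 3.00 | 11.6 |
| red | 6.00 | 14.4 |
| grey | 0.500 | 4.6 |
| grey | 1.50 | 17.2 |
| grey | 3.00 | 26.1 |
| grey | 4.00 | 30.1 |
| grey | 6.00 | 33.9 |

(readings scatter by 0.5 percentage points)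

- which of the two ends with the longer chains by the average number of monomer units in a chain (chains begun, living or dead) ("neither" if they lie within 10%) (west / south / neither)
- average number of monomer units in a chain (chains begun, living or dead) at the end, west
- average number of monomer units in a chain (chains begun, living or dead) at the end, south

- the average divides the monomer in chains by the number of chains begun, living and dead together
- the numbers in the tables scatter by 0.5 percentage points (one standard deviation)
- the earlier runs do not show the number of chains; that part of a forecast is a guess

I worked with the fraction of Z (monomer) left and not with the J (monomer in chains) made. My quantity was s, the dose per unit of L: the logarithm of Z charged over Z charged minus J at the end, divided by the L charged. This reads growth as pseudo-first-order in Z. Red gave 0.120 mM⁻¹ and grey 0.125 mM⁻¹, so I kept the mean, 0.123 mM⁻¹.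

The runs do not count chains, but if both flasks turn the same share of their L into chains, that share cancels in R. J proportional to L put R at 1 from above, and equal J in both flasks put it at 0.625 from below. Using s tightened this: the two readings, crossed between the flasks, gave 0.883 to 0.954, and the mean s gave 0.918. I committed to neither.

The forecast said neither, with 10.5 for west and 9.7 for south, taking “chains ≈ L if efficiency is about 1, which is the guess”. Its ratio, 0.924, stood inside my bracket.

The flasks gave neither, with 11.1 for west and 10.8 for south, so R was 0.973, above the upper end of my bracket.

    2 G → Q (k = 2.10 L mol⁻¹ min⁻¹)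
    Z + G → J + G, rate k2*[G]*[Z] (k = 4.57 L mol⁻¹ min⁻¹)
    G + Z → X (k = 0.435 L mol⁻¹ min⁻¹)
    Z + L → G + J (k = 0.105 L mol⁻¹ min⁻¹)

The equal share gave way: at 6.00 h west kept 4.81% of its L and south 7.05%. With the using up of L taken away, the simulated runs give 9.84 for west and 9.23 for south, a ratio of 0.938, so that using up is part of the rise in R. The path from G + Z to X turned the answer further: taken away, it left west at 36.9 in place of 11.1. The neighbour flask, a west charged with 6.30 mM of L, where s puts J at 53.9%, held J at 57.3%.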